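## Structural features

The target is a 14-membered carbocycle (C1–C14) with three trisubstituted ring alkenes, C3=C4, C7=C8 and C11=C12, each separated from the next by two CH2 groups. C4 carries a hydroxymethyl group; C8 and C12 carry methyl groups. The only stereocentre is C1 (R), an all-carbon allylic methine between the ring methylenes C2 and C14. It bears the exocyclic 1,1-disubstituted alkene C15=C16, and C15 continues into a 4-methylpent-3-enyl chain. No stereocentre has a neighbour, so C1 must be set by a reagent. The ring alkene geometries are fixed: hydroxymethyl cis to C2 at C3=C4 (Z by the sequence rule, with C2 and C5 trans in the ring), C6 and C9 trans at C7=C8 (E), C10 and C13 cis at C11=C12 (Z). Fragile points are the five isolated, electron-rich alkenes (acid would cause migration or transannular cyclisation), the primary allylic alcohol and the methylene C2 between C1 and C3. The difficulty is to close an entropically unfavourable 14-membered ring without disturbing three alkene geometries, and to fix a lone stereocentre that has no heteroatom. The key step uses the C3=C4–CH2OH unit: read as a reduced (Z)-2-alkyl-enoate, it comes from a C3 aldehyde and a C4 phosphonoester. Because C2 is a plain methylene, the aldehyde is unhindered and C1 cannot epimerise.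

## Logic of the disconnections

**31 ⇒ 30.** No skeletal bond is cut; the hydroxymethyl carbon on C4 is taken back to a methyl ester. This makes C4 the α-carbon of an ester and opens it to carbanion chemistry. The forward step must reduce a (Z)-enoate 1,2 only and move none of the alkenes.

**30 ⇒ 29.** The C3=C4 double bond is cut, which opens the ring. This is the one ring alkene next to a functionalised carbon, and the required geometry (ester cis to C2) is the kinetic outcome of a trifluoroethyl phosphonate olefination. The macrocycle becomes one open chain, and ring closure and the third alkene geometry are solved together. The forward step needs cyclisation to beat oligomerisation and the ester to end cis to C2.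

**29 ⇒ 28 ⇒ 27.** No C–C bond is cut; the C3 aldehyde goes back to the alcohol and then to its silyl ether. An enolisable aldehyde cannot be stored next to an acidic phosphonoacetate, and a silyl ether (not a benzylic ether, whose CH2 would compete in the later deprotonation) survives the organolithium steps. The forward steps must be close to neutral.

**27 ⇒ 24 + 25.** The C4–C5 bond is cut. C4 is the acidic carbon of a purchasable phosphonoacetate and C5 is an unbranched primary carbon. All steps before this one are thereby free of the base-sensitive phosphonate. C5 is carried as a chloride, which needs no protecting group and survives the organometallic steps. The forward step needs clean mono-alkylation at an unactivated primary centre.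

**24 ⇒ 20 + 17 (17 from 16).** The C1–C15 bond is cut. C1 is bonded to the substituted carbon of a 1,1-disubstituted alkene, which a boron-to-carbon shift onto an alkenyl group delivers with retention. The eight-carbon side chain comes from a purchasable methyl ketone and C1 becomes a C–B centre. The forward step must tolerate three other alkenes in the presence of iodine.

**20 ⇒ 15 + 12.** The C1–C14 bond is cut. A configurationally defined carbenoid at C1 joined to a primary boronate at C14 creates the stereocentre under reagent control from two achiral pieces. Working the stereochemical course through (retentive borylation, invertive migration, retentive alkenylation) shows that the R centre needs (+)-sparteine; the (−)-enantiomer would give the wrong enantiomer. The forward step needs highly selective deprotonation and complete migration.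

**15 ⇒ 14 ⇒ 13.** Only C–O bonds are cut: carbamate, then silyl ether, back to the symmetrical diol. The forward steps need mono-functionalisation of the diol.

**12 ⇒ 10 + 11.** The C13–C14 bond is cut. C13 is allylic and so a good electrophile; C14 arrives with its boron from a geminal diboryl one-carbon unit. Boron is therefore introduced only after the aluminium chemistry. The forward step must attack the primary allylic terminus without transposition and leave the C5 chloride alone.

**10 ⇒ 9 ⇒ 5 + 6.** The C6–C7 and C8–CH3 bonds are cut (the methyl comes from AlMe3). Syn-methylmetalation of a terminal alkyne fixes the E geometry of C7=C8, and the epoxide brings C5 and C6 with oxygen on C5. The diol is then chlorinated at both ends in one operation. The forward step needs regio- and stereoselective carbometalation in the presence of a free hydroxyl.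

**5 ⇒ 4 ⇒ 2 + 3, and 2 ⇒ 1.** The C11=C12 double bond is cut. With C13 cis to C10 it is again a reduced (Z)-2-methyl-enoate, so the logic of the key step is used here intermolecularly. This reaches three purchasable compounds. The forward step needs high Z-selectivity with an enolisable aldehyde.

## Other disconnections considered

**Alternative 1:** The cut removes C1–C14 and C2–C3 together.

- **Forward step:** Vinyllithium adds to the C14 boron of the open chain A1, which also carries the (Z)-bromoalkene at C3. Pd(OAc)2 with a MandyPhos ligand inserts into the C3–Br bond, the alkenylpalladium activates the vinyl group, C14 shifts from boron to C1 and reductive elimination joins C2 to C3. This would give the macrocyclic secondary boronate A2; Zweifel alkenylation and desilylation would finish.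
- **In favour:** Ring closure, two C–C bonds and the C1 stereocentre come from one catalytic enantioselective step. A1 is achiral, no stoichiometric chiral diamine is needed, and no redox steps follow ring closure. On catalyst economy and on steps after ring closure this alternative is the better one. The Zweifel step is common to both plans, so they are equal there.
- **Against:** This coupling is established between two molecules; a 14-membered closure has no close precedent. The electrophile is a hindered trisubstituted alkenyl bromide, and bromide tends to inhibit the metallate shift. Vinyllithium would have to add to boron without bromine–lithium exchange at C3. Direct transmetalation (a plain Suzuki-type closure) could compete, and enantioselectivity inside a macrocyclic transition state is an open question.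
- **Comparison:** A1 needs the C3=C4 geometry as a stereodefined bromoalkene, which is harder to prepare than an enoate formed during ring closure. Mechanistically, the chosen olefination has predictable, substrate-independent Z control. The alternative could be two or three steps shorter, but all its risk sits in one unprecedented step.

**Alternative 2:** The cut is C1–C14, with C15=C16 arising by allylic transposition.

- **Forward step:** The 18-membered allylic macrolactone A3 (an E-configured C1=C15 alkene is assumed) is converted into its boron enolate with a chiral 2-bromo-1,3,2-diazaborolidine and triethylamine. The [3,3] shift would give the ring-contracted acid A4.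
- **In favour:** Macrolactonisation is among the most dependable large-ring closures, and on that point this alternative is the better one. The contraction is intramolecular and needs no dilution. C1 and the exocyclic methylene arise together.
- **Against:** The chiral boron reagent is stoichiometric and must be prepared. A4 carries a carboxyl group and a second stereocentre at C14 that the target lacks. Removing it needs a radical decarboxylation, and a C14 radical sits next to C15=C16 and across the ring from C11=C12. A3 also needs a stereodefined trisubstituted C1=C15 alkene skipped to C3=C4 through C2. The sense at C1 depends on enolate geometry and on chair versus boat in a macrocyclic transition state.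
- **Comparison:** Structurally, the alternative builds a centre only to erase it. Mechanistically, the outcome at C1 is harder to predict than in lithiation–borylation, whose stereochemical course is fixed step by step. In step count it is longer by the decarboxylation and protecting-group operations.

**Alternative 3:** The cut is C9–C10, between two allylic carbons.

- **Forward step:** The open chain A5 holds an (E)-allylic phenyl sulfone at C9 and a (Z)-allylic bromide at C10. KN(SiMe3)2 at high dilution generates the sulfonyl carbanion, which displaces the bromide and would give the macrocyclic sulfone A6 as a C9 epimer mixture. Reductive desulfonylation and desilylation would follow.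
- **In favour:** Alkylation by a sulfone-stabilised allylic carbanion is a classic closure for 14-membered terpenoid rings. On ring-closing precedent it is the equal of the chosen plan, and perhaps better for this ring type. No alkene geometry or stereocentre is at stake in the closure, and the anion is soft and weakly basic.
- **Against:** All three ring alkenes, including the (Z)-hydroxymethyl alkene, must already be in the chain. The Z-enoate chemistry is therefore still needed, as a separate intermolecular step with reduction and protection. Reductive removal of an allylic sulfone can shift or scramble C7=C8. Attack at the far end of the allylic bromide and γ-alkylation of the sulfonyl anion are possible leaks.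
- **Comparison:** The chosen plan forms the C3=C4 alkene and the ring in one step and leaves an ester one reduction from the target. The alternative spends steps on sulfone and bromide installation and on two post-closure operations, so it is longer by about three or four steps. Mechanistically, both closures are irreversible and run under dilution, so they are equal there.

Key step: step 15

Remark: atoms are numbered C1 (stereocentre) to C14 round the ring with C15=C16 exocyclic; 3, 11 and (+)-sparteine are taken as purchasable; organometallic intermediates made by a separate operation are numbered, while simple conjugate bases and olefination adducts are treated in the Why lines (TBS = tert-butyldimethylsilyl).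

## Route

**Step 1**
Reactants: 1 pent-4-yn-1-ol
Product: 2 pent-4-ynal
Conditions: (COCl)2, DMSO, CH2Cl2, −78 °C; Et3N, −78 °C → rt
Reagents that add atoms: none
Why: Swern oxidation stops at the aldehyde under anhydrous, non-acidic conditions and leaves the terminal alkyne alone; the volatile aldehyde should be carried on as a dried solution.

**Step 2**
Reactants: 2 pent-4-ynal; 3 ethyl 2-[bis(2,2,2-trifluoroethoxy)phosphoryl]propanoate
Product: 4 ethyl (2Z)-2-methylhept-2-en-6-ynoate
Conditions: 3, KN(SiMe3)2, 18-crown-6, THF, −78 °C; then 2, −78 °C
Reagents that add atoms: none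
Why: Still–Gennari olefination: the preformed potassium phosphonate adds to the aldehyde and the adduct collapses faster than it reverts, which should give the trisubstituted (Z)-enoate (ester cis to the chain), the future C11=C12 with C13 cis to C10.

**Step 3**
Reactants: 4 ethyl (2Z)-2-methylhept-2-en-6-ynoate
Product: 5 (2Z)-2-methylhept-2-en-6-yn-1-ol
Conditions: iBu2AlH, CH2Cl2, −78 → 0 °C; aq. potassium sodium tartrate
Reagents that add atoms: none
Why: 1,2-Reduction of the conjugated ester by iBu2AlH at low temperature gives the allylic alcohol without touching the alkyne or the alkene geometry.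

**Step 4**
Reactants: 5 (2Z)-2-methylhept-2-en-6-yn-1-ol; 6 oxirane
Product: 9 (2Z,6E)-2,6-dimethylnona-2,6-diene-1,9-diol, via alkenylalane 7 (not isolated), via dilithium alanate 8 (not isolated)
Conditions: AlMe3 (3.5 equiv), Cp2ZrCl2 (0.25 equiv), CH2Cl2, 0 °C → rt; evaporation; nBuLi, THF/hexane, −78 → 0 °C; 6, 0 °C → rt; aq. potassium sodium tartrate
Reagents that add atoms: trimethylaluminium, C[Al](C)C
Why: Zirconium-catalysed methylalumination adds CH3 and Al syn across the terminal alkyne, with CH3 on the inner carbon (C8) and Al on C7, while the hydroxyl is held as its aluminium alkoxide (7). The alanate 8 transfers the alkenyl group to oxirane with retention, so C9 and C6 end trans (7E) and C5 arrives as a primary alcohol.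

**Step 5**
Reactants: 9 (2Z,6E)-2,6-dimethylnona-2,6-diene-1,9-diol
Product: 10 (2Z,6E)-1,9-dichloro-2,6-dimethylnona-2,6-diene
Conditions: PPh3 (2.4 equiv), CCl4, reflux
Reagents that add atoms: tetrachloromethane, ClC(Cl)(Cl)Cl
Why: Appel chlorination converts both primary alcohols by SN2 displacement of the alkoxyphosphonium ion; this method turns 2-methylallylic alcohols of this type into their chlorides without allylic transposition or loss of geometry.

**Step 6**
Reactants: 10 (2Z,6E)-1,9-dichloro-2,6-dimethylnona-2,6-diene; 11 2,2'-methylenebis(4,4,5,5-tetramethyl-1,3,2-dioxaborolane)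
Product: 12 2-[(3Z,7E)-10-chloro-3,7-dimethyldeca-3,7-dien-1-yl]-4,4,5,5-tetramethyl-1,3,2-dioxaborolane
Conditions: 11 (1.5 equiv), NaOtBu (1.5 equiv), THF, 0 °C; then 10, 0 °C → rt
Reagents that add atoms: none
Why: Alkoxide-promoted deborylative alkylation of a geminal bis(boronate): tert-butoxide removes one boryl group of 11, and the α-boryl carbanion displaces the allylic chloride at its unhindered primary terminus (SN2), adding C14 with its boron. The unactivated primary chloride at C5 is far less reactive and should be kept.

**Step 7**
Reactants: 13 propane-1,3-diol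
Product: 14 3-{[tert-butyl(dimethyl)silyl]oxy}propan-1-ol
Conditions: NaH (1.0 equiv), THF, 0 °C → rt; TBSCl (1.0 equiv)
Reagents that add atoms: tert-butyldimethylsilyl chloride, CC(C)(C)[Si](C)(C)Cl
Why: O-Silylation through the sparingly soluble monosodium alkoxide of the symmetrical diol should stop at the monoether.

**Step 8**
Reactants: 14 3-{[tert-butyl(dimethyl)silyl]oxy}propan-1-ol
Product: 15 3-{[tert-butyl(dimethyl)silyl]oxy}propyl N,N-di(propan-2-yl)carbamate
Conditions: iPr2NCOCl, Et3N, CH2Cl2, reflux
Reagents that add atoms: N,N-diisopropylcarbamoyl chloride, CC(C)N(C(C)C)C(Cl)=O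
Why: Carbamoylation of the primary alcohol gives the hindered carbamate that directs α-lithiation and later serves as the leaving group.

**Step 9**
Reactants: 16 6-methylhept-5-en-2-one
Product: 17 N'-[(2E)-6-methylhept-5-en-2-ylidene]-2,4,6-tri(propan-2-yl)benzenesulfonohydrazide
Conditions: 2,4,6-iPr3C6H2SO2NHNH2, MeOH, rt
Reagents that add atoms: 2,4,6-triisopropylbenzenesulfonyl hydrazide, CC(C)c1cc(C(C)C)c(S(=O)(=O)NN)c(C(C)C)c1
Why: Condensation of the methyl ketone with the arylsulfonyl hydrazide gives the hydrazone that serves as the Shapiro precursor of the 2-lithio-1-alkene.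

**Step 10**
Reactants: 15 3-{[tert-butyl(dimethyl)silyl]oxy}propyl N,N-di(propan-2-yl)carbamate; 12 2-[(3Z,7E)-10-chloro-3,7-dimethyldeca-3,7-dien-1-yl]-4,4,5,5-tetramethyl-1,3,2-dioxaborolane
Product: 20 tert-butyl{[(3R,6Z,10E)-13-chloro-6,10-dimethyl-3-(4,4,5,5-tetramethyl-1,3,2-dioxaborolan-2-yl)trideca-6,10-dien-1-yl]oxy}dimethylsilane, via lithiated carbamate 18 (not isolated), via boronate complex 19 (not isolated)
Conditions: 15 (1.3 equiv), sBuLi, (+)-sparteine, Et2O, −78 °C, 5 h; 12, −78 °C, 1 h; MgBr2·OEt2, −78 °C → reflux
Reagents that add atoms: none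
Why: Sparteine-mediated carbamate lithiation–borylation: sBuLi/(+)-sparteine removes the pro-R hydrogen next to the carbamate oxygen to give the configurationally stable (R)-organolithium 18, which is borylated with retention to 19. Anti-periplanar 1,2-shift of the C14 alkyl group with loss of the carbamate (inversion at carbon) then sets C1 as the (R)-boronate; the silyl ether and the alkyl chloride are spectators at −78 °C.

**Step 11**
Reactants: 17 N'-[(2E)-6-methylhept-5-en-2-ylidene]-2,4,6-tri(propan-2-yl)benzenesulfonohydrazide; 20 tert-butyl{[(3R,6Z,10E)-13-chloro-6,10-dimethyl-3-(4,4,5,5-tetramethyl-1,3,2-dioxaborolan-2-yl)trideca-6,10-dien-1-yl]oxy}dimethylsilane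
Product: 24 tert-butyl{[(3R,6Z,10E)-13-chloro-6,10-dimethyl-3-(6-methylhepta-1,5-dien-2-yl)trideca-6,10-dien-1-yl]oxy}dimethylsilane, via alkenyllithium 21 (not isolated), via alkenylboronate complex 22 (not isolated), via iodoboronate 23 (not isolated)
Conditions: 17 (2.5 equiv), nBuLi (5.0 equiv), THF, −78 → 0 °C; 20, THF, −78 °C; I2, THF, −78 °C; NaOMe, MeOH, −78 °C → rt
Reagents that add atoms: none
Why: Shapiro fragmentation of 17 (second deprotonation at the methyl group) gives the 2-lithio-1-alkene 21, which adds to boron to form 22. In the Zweifel olefination, iodine activates the alkenyl group, the C1 carbon shifts from boron to C15 with retention (23), and methoxide triggers anti-elimination of boron and iodine to release the 1,1-disubstituted alkene.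

**Step 12**
Reactants: 24 tert-butyl{[(3R,6Z,10E)-13-chloro-6,10-dimethyl-3-(6-methylhepta-1,5-dien-2-yl)trideca-6,10-dien-1-yl]oxy}dimethylsilane; 25 methyl 2-[bis(2,2,2-trifluoroethoxy)phosphoryl]acetate
Product: 27 methyl (5E,9Z,13R)-2-[bis(2,2,2-trifluoroethoxy)phosphoryl]-13-(2-{[tert-butyl(dimethyl)silyl]oxy}ethyl)-6,10,18-trimethyl-14-methylidenenonadeca-5,9,17-trienoate, via primary iodide 26 (not isolated)
Conditions: 25 (3 equiv), NaH (2.5 equiv), THF, 0 °C; then 24, NaI (1.5 equiv), DMF, 60 °C
Reagents that add atoms: none
Why: C-Alkylation of the sodium phosphonoacetate, a soft and weakly basic carbon nucleophile, by the primary iodide 26 formed in the flask by Finkelstein exchange creates the C4–C5 bond. Excess 25 holds back dialkylation, and C4 forms as an epimer mixture that does not matter.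

**Step 13**
Reactants: 27 methyl (5E,9Z,13R)-2-[bis(2,2,2-trifluoroethoxy)phosphoryl]-13-(2-{[tert-butyl(dimethyl)silyl]oxy}ethyl)-6,10,18-trimethyl-14-methylidenenonadeca-5,9,17-trienoate
Product: 28 methyl (5E,9Z,13R)-2-[bis(2,2,2-trifluoroethoxy)phosphoryl]-13-(2-hydroxyethyl)-6,10,18-trimethyl-14-methylidenenonadeca-5,9,17-trienoate
Conditions: HF·pyridine, pyridine, THF, 0 °C → rt
Reagents that add atoms: none
Why: Fluoride cleavage of the primary silyl ether with buffered HF·pyridine is mild enough for the acidic phosphonoacetate, the trifluoroethyl esters and the alkenes.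

**Step 14**
Reactants: 28 methyl (5E,9Z,13R)-2-[bis(2,2,2-trifluoroethoxy)phosphoryl]-13-(2-hydroxyethyl)-6,10,18-trimethyl-14-methylidenenonadeca-5,9,17-trienoate
Product: 29 methyl (5E,9Z,13R)-2-[bis(2,2,2-trifluoroethoxy)phosphoryl]-6,10,18-trimethyl-14-methylidene-13-(2-oxoethyl)nonadeca-5,9,17-trienoate
Conditions: Dess–Martin periodinane, pyridine, CH2Cl2, 0 °C → rt
Reagents that add atoms: none
Why: Dess–Martin oxidation gives the aldehyde under near-neutral conditions, so the phosphonoacetate is not deprotonated and cannot condense early; C1 is β to the new carbonyl and cannot epimerise.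

**Step 15**
Reactants: 29 methyl (5E,9Z,13R)-2-[bis(2,2,2-trifluoroethoxy)phosphoryl]-6,10,18-trimethyl-14-methylidene-13-(2-oxoethyl)nonadeca-5,9,17-trienoate
Product: 30 methyl (1Z,4E,8Z,12R)-5,9-dimethyl-12-(6-methylhepta-1,5-dien-2-yl)cyclotetradeca-1(14),4,8-triene-1-carboxylate
Conditions: KN(SiMe3)2 (1.05 equiv), 18-crown-6 (5 equiv), THF, −78 → −40 °C; 29 added by syringe pump to a final concentration of about 1 mM; cold quench with aq. NH4Cl
Reagents that add atoms: none
Why: KN(SiMe3)2 removes the C4 hydrogen of the phosphonoacetate, which is far more acidic than the aldehyde α-hydrogens, and the crown ether strips potassium from the carbanion so that it adds to the C3 aldehyde of the same chain without chelation. The electron-poor bis(trifluoroethyl) phosphonate makes cycloelimination of the oxaphosphetane faster than reversal of the addition, so the kinetically preferred adduct goes straight to the alkene with the ester cis to C2; this is the Still–Gennari form of the intramolecular Horner–Wadsworth–Emmons reaction, the closest known reaction type and one established for large rings. The 14-membered ring closes by a 14-exo-trig addition of C4 to the aldehyde carbon followed by loss of potassium bis(trifluoroethyl) phosphate, and C3=C4 is the only new skeletal bond. No stereocentre is created: both C4 epimers of 29 give the same planar carbanion, and C1, β to the aldehyde, keeps its R configuration. Ring closure over oligomerisation is secured by slow addition to high dilution, by the unhindered CH2–CHO terminus and by the two preset trisubstituted alkenes that stiffen the chain. Z over E is secured by the trifluoroethyl esters, the dissociated potassium counter-ion and the low temperature, and the ring helps, since the Z-enoate puts C2 and C5 trans across C3=C4, the less strained arrangement in a 14-membered triene. A near-stoichiometric amount of base and a cold quench avoid γ-deprotonation of the product.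

**Step 16**
Reactants: 30 methyl (1Z,4E,8Z,12R)-5,9-dimethyl-12-(6-methylhepta-1,5-dien-2-yl)cyclotetradeca-1(14),4,8-triene-1-carboxylate
Product: 31 [(1Z,4E,8Z,12R)-5,9-dimethyl-12-(6-methylhepta-1,5-dien-2-yl)cyclotetradeca-1(14),4,8-trien-1-yl]methanol
Conditions: iBu2AlH (2.5 equiv), CH2Cl2, −78 → 0 °C; aq. potassium sodium tartrate
Reagents that add atoms: none
Why: 1,2-Reduction of the conjugated ester by iBu2AlH gives the allylic alcohol without conjugate reduction or alkene migration; the product is the target, (1R,3Z,7E,11Z) in the ring numbering used here.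

## Compound list

1 | pent-4-yn-1-ol | C#CCCCO | starting material
2 | pent-4-ynal | C#CCCC=O | intermediate
3 | ethyl 2-[bis(2,2,2-trifluoroethoxy)phosphoryl]propanoate (racemic) | CCOC(=O)C(C)P(=O)(OCC(F)(F)F)OCC(F)(F)F | starting material
4 | ethyl (2Z)-2-methylhept-2-en-6-ynoate | CCOC(=O)/C(C)=C\CCC#C | intermediate
5 | (2Z)-2-methylhept-2-en-6-yn-1-ol | OC/C(C)=C\CCC#C | intermediate
6 | oxirane | C1CO1 | starting material
7 | dimethyl{(1E,5Z)-7-[(dimethylalumanyl)oxy]-2,6-dimethylhepta-1,5-dien-1-yl}alumane | C[Al](C)OC/C(C)=C\CC/C(C)=C/[Al](C)C | intermediate (not isolated)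
8 | dilithium butyl{(1E,5Z)-7-[(butyldimethylaluminato)oxy]-2,6-dimethylhepta-1,5-dien-1-yl}dimethylaluminate | [Li+].[Li+].CCCC[Al-](C)(C)OC/C(C)=C\CC/C(C)=C/[Al-](C)(C)CCCC | intermediate (not isolated)
9 | (2Z,6E)-2,6-dimethylnona-2,6-diene-1,9-diol | OC/C(C)=C\CC/C(C)=C/CCO | intermediate
10 | (2Z,6E)-1,9-dichloro-2,6-dimethylnona-2,6-diene | ClC/C(C)=C\CC/C(C)=C/CCCl | intermediate
11 | 2,2'-methylenebis(4,4,5,5-tetramethyl-1,3,2-dioxaborolane) | CC1(C)OB(CB2OC(C)(C)C(C)(C)O2)OC1(C)C | starting material
12 | 2-[(3Z,7E)-10-chloro-3,7-dimethyldeca-3,7-dien-1-yl]-4,4,5,5-tetramethyl-1,3,2-dioxaborolane | CC1(C)OB(CC/C(C)=C\CC/C(C)=C/CCCl)OC1(C)C | intermediate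
13 | propane-1,3-diol | OCCCO | starting material
14 | 3-{[tert-butyl(dimethyl)silyl]oxy}propan-1-ol | CC(C)(C)[Si](C)(C)OCCCO | intermediate
15 | 3-{[tert-butyl(dimethyl)silyl]oxy}propyl N,N-di(propan-2-yl)carbamate | CC(C)N(C(C)C)C(=O)OCCCO[Si](C)(C)C(C)(C)C | intermediate
16 | 6-methylhept-5-en-2-one | CC(=O)CCC=C(C)C | starting material
17 | N'-[(2E)-6-methylhept-5-en-2-ylidene]-2,4,6-tri(propan-2-yl)benzenesulfonohydrazide | C/C(CCC=C(C)C)=N\NS(=O)(=O)c1c(C(C)C)cc(C(C)C)cc1C(C)C | intermediate
18 | (1R)-3-{[tert-butyl(dimethyl)silyl]oxy}-1-lithiopropyl N,N-di(propan-2-yl)carbamate, as its (+)-sparteine complex | [Li][C@H](CCO[Si](C)(C)C(C)(C)C)OC(=O)N(C(C)C)C(C)C | intermediate (not isolated)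
19 | lithium boronate complex of 18 and 12 (boron carries the pinacolate, the C14 alkyl group and the (R)-carbamoyloxy carbon C1) | [Li+].CC1(C)O[B-](CC/C(C)=C\CC/C(C)=C/CCCl)([C@H](CCO[Si](C)(C)C(C)(C)C)OC(=O)N(C(C)C)C(C)C)OC1(C)C | intermediate (not isolated)
20 | tert-butyl{[(3R,6Z,10E)-13-chloro-6,10-dimethyl-3-(4,4,5,5-tetramethyl-1,3,2-dioxaborolan-2-yl)trideca-6,10-dien-1-yl]oxy}dimethylsilane | CC1(C)OB(OC1(C)C)[C@H](CC/C(C)=C\CC/C(C)=C/CCCl)CCO[Si](C)(C)C(C)(C)C | intermediate
21 | (6-methylhepta-1,5-dien-2-yl)lithium | [Li]C(=C)CCC=C(C)C | intermediate (not isolated)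
22 | lithium boronate complex of 21 and 20 (boron carries the pinacolate, the alkenyl group and the (R)-C1 alkyl group) | [Li+].CC1(C)O[B-](C(=C)CCC=C(C)C)([C@H](CC/C(C)=C\CC/C(C)=C/CCCl)CCO[Si](C)(C)C(C)(C)C)OC1(C)C | intermediate (not isolated)
23 | tert-butyl{[(3R,6Z,10E)-13-chloro-3-[1-iodo-6-methyl-2-(4,4,5,5-tetramethyl-1,3,2-dioxaborolan-2-yl)hept-5-en-2-yl]-6,10-dimethyltrideca-6,10-dien-1-yl]oxy}dimethylsilane (boron-bearing carbon undefined) | CC1(C)OB(OC1(C)C)C(CI)(CCC=C(C)C)[C@H](CC/C(C)=C\CC/C(C)=C/CCCl)CCO[Si](C)(C)C(C)(C)C | intermediate (not isolated)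
24 | tert-butyl{[(3R,6Z,10E)-13-chloro-6,10-dimethyl-3-(6-methylhepta-1,5-dien-2-yl)trideca-6,10-dien-1-yl]oxy}dimethylsilane | C=C(CCC=C(C)C)[C@H](CC/C(C)=C\CC/C(C)=C/CCCl)CCO[Si](C)(C)C(C)(C)C | intermediate
25 | methyl 2-[bis(2,2,2-trifluoroethoxy)phosphoryl]acetate | COC(=O)CP(=O)(OCC(F)(F)F)OCC(F)(F)F | starting material
26 | tert-butyl{[(3R,6Z,10E)-13-iodo-6,10-dimethyl-3-(6-methylhepta-1,5-dien-2-yl)trideca-6,10-dien-1-yl]oxy}dimethylsilane | C=C(CCC=C(C)C)[C@H](CC/C(C)=C\CC/C(C)=C/CCI)CCO[Si](C)(C)C(C)(C)C | intermediate (not isolated)
27 | methyl (5E,9Z,13R)-2-[bis(2,2,2-trifluoroethoxy)phosphoryl]-13-(2-{[tert-butyl(dimethyl)silyl]oxy}ethyl)-6,10,18-trimethyl-14-methylidenenonadeca-5,9,17-trienoate (both C2 epimers) | C=C(CCC=C(C)C)[C@H](CC/C(C)=C\CC/C(C)=C/CCC(C(=O)OC)P(=O)(OCC(F)(F)F)OCC(F)(F)F)CCO[Si](C)(C)C(C)(C)C | intermediate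
28 | methyl (5E,9Z,13R)-2-[bis(2,2,2-trifluoroethoxy)phosphoryl]-13-(2-hydroxyethyl)-6,10,18-trimethyl-14-methylidenenonadeca-5,9,17-trienoate | C=C(CCC=C(C)C)[C@H](CC/C(C)=C\CC/C(C)=C/CCC(C(=O)OC)P(=O)(OCC(F)(F)F)OCC(F)(F)F)CCO | intermediate
29 | methyl (5E,9Z,13R)-2-[bis(2,2,2-trifluoroethoxy)phosphoryl]-6,10,18-trimethyl-14-methylidene-13-(2-oxoethyl)nonadeca-5,9,17-trienoate | C=C(CCC=C(C)C)[C@H](CC/C(C)=C\CC/C(C)=C/CCC(C(=O)OC)P(=O)(OCC(F)(F)F)OCC(F)(F)F)CC=O | intermediate
30 | methyl (1Z,4E,8Z,12R)-5,9-dimethyl-12-(6-methylhepta-1,5-dien-2-yl)cyclotetradeca-1(14),4,8-triene-1-carboxylate | C=C(CCC=C(C)C)[C@H]1C/C=C(\C(=O)OC)CC/C=C(\C)CC/C=C(/C)CC1 | intermediate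
31 | [(1Z,4E,8Z,12R)-5,9-dimethyl-12-(6-methylhepta-1,5-dien-2-yl)cyclotetradeca-1(14),4,8-trien-1-yl]methanol | C=C(CCC=C(C)C)[C@H]1C/C=C(\CO)CC/C=C(\C)CC/C=C(/C)CC1 | target

## Step count and least certain steps

Total step count: 16. Longest linear sequence: 13 steps (steps 1–6 and 10–16), 11 of them before the key step.

**Step 15 (key step).** The most likely failures are olefination between two molecules, which gives oligomers in competition with the 14-membered closure, and partial loss of Z-selectivity if the adduct has to be warmed before it collapses. Enolisation of the aldehyde by the strong base is a further leak. A milder base system (K2CO3, 18-crown-6, toluene) is a change of conditions only. The fallback changes the phosphonate class and the base regime. It sets out from 24. Alkylation with ethyl 2-[bis(2-methylphenoxy)phosphoryl]acetate (NaH, NaI, DMF) would give the di-o-tolyl phosphonate silyl ether F1. HF·pyridine would give the alcohol F2, and Dess–Martin oxidation the aldehyde F3. Cyclisation under the Ando variant of the Horner–Wadsworth–Emmons reaction (NaI, DBU, THF, 0 °C, slow addition) relies on the aryloxy groups for Z-selectivity under weakly basic, sodium-chelated conditions and would give the macrocyclic ethyl ester F4. Reduction with iBu2AlH brings the route back at 31.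

**Step 4.** The aluminium alkoxide may tie up AlMe3 and nBuLi in aggregates, so carbometalation could stall or the alkenyl group could be protonated on work-up without being transferred to oxirane. The fallback masks the hydroxyl first. It sets out from 5: silylation (TBSCl, imidazole) would give the silyl ether F5. The same methylalumination, alanate formation and epoxide opening would give the mono-protected diol F6. Bu4NF returns the route at 9.

**Step 6.** The carbanion could attack the internal alkene carbon with allylic shift, tert-butoxide could substitute or eliminate the allylic chloride, and some reaction at the C5 chloride is possible. The fallback separates carbanion formation from loss of boron. It sets out from 10: 11 is deprotonated with lithium 2,2,6,6-tetramethylpiperidide (THF, 0 °C) and alkylated by 10 to give the geminal bis(boronate) F7. One boryl group is then removed by NaOtBu in the presence of tert-butanol, which returns the route at 12.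

**Step 10.** The silyl ether oxygen may compete with the diamine for lithium and erode the enantioselectivity of the deprotonation. The boronate complex may also revert instead of rearranging on warming. The fallback isolates the carbenoid precursor. It sets out from 15: lithiation as in step 10 and trapping with Me3SnCl (retention) would give the (R)-stannane F8, whose enantiomeric purity can be checked and raised. Tin–lithium exchange (nBuLi, Et2O, −78 °C, retention), addition of 12 and the same MgBr2·OEt2-assisted rearrangement return the route at 20.

**Step 12.** Substitution at the unactivated primary halide by the hindered, weakly nucleophilic anion may be slow, leaving room for dialkylation and for base-induced loss of hydrogen halide. The fallback alkylates a more nucleophilic phosphonate and then exchanges the phosphorus esters. It sets out from 24: trimethyl phosphonoacetate (NaH, NaI, DMF) would give the dimethyl phosphonate F9. Me3SiBr with pyridine would give the bis(trimethylsilyl) phosphonate F10, and (COCl)2 with catalytic DMF the phosphonic dichloride F11. 2,2,2-Trifluoroethanol with iPr2NEt returns the route at 27.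

## Further compounds

F1 | step 15 | ethyl (5E,9Z,13R)-2-[bis(2-methylphenoxy)phosphoryl]-13-(2-{[tert-butyl(dimethyl)silyl]oxy}ethyl)-6,10,18-trimethyl-14-methylidenenonadeca-5,9,17-trienoate | C=C(CCC=C(C)C)[C@H](CC/C(C)=C\CC/C(C)=C/CCC(C(=O)OCC)P(=O)(Oc1ccccc1C)Oc1ccccc1C)CCO[Si](C)(C)C(C)(C)C
F2 | step 15 | ethyl (5E,9Z,13R)-2-[bis(2-methylphenoxy)phosphoryl]-13-(2-hydroxyethyl)-6,10,18-trimethyl-14-methylidenenonadeca-5,9,17-trienoate | C=C(CCC=C(C)C)[C@H](CC/C(C)=C\CC/C(C)=C/CCC(C(=O)OCC)P(=O)(Oc1ccccc1C)Oc1ccccc1C)CCO
F3 | step 15 | ethyl (5E,9Z,13R)-2-[bis(2-methylphenoxy)phosphoryl]-6,10,18-trimethyl-14-methylidene-13-(2-oxoethyl)nonadeca-5,9,17-trienoate | C=C(CCC=C(C)C)[C@H](CC/C(C)=C\CC/C(C)=C/CCC(C(=O)OCC)P(=O)(Oc1ccccc1C)Oc1ccccc1C)CC=O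
F4 | step 15 | ethyl (1Z,4E,8Z,12R)-5,9-dimethyl-12-(6-methylhepta-1,5-dien-2-yl)cyclotetradeca-1(14),4,8-triene-1-carboxylate | C=C(CCC=C(C)C)[C@H]1C/C=C(\C(=O)OCC)CC/C=C(\C)CC/C=C(/C)CC1
F5 | step 4 | tert-butyldimethyl{[(2Z)-2-methylhept-2-en-6-yn-1-yl]oxy}silane | CC(C)(C)[Si](C)(C)OC/C(C)=C\CCC#C
F6 | step 4 | (3E,7Z)-9-{[tert-butyl(dimethyl)silyl]oxy}-4,8-dimethylnona-3,7-dien-1-ol | OCC/C=C(\C)CC/C=C(/C)CO[Si](C)(C)C(C)(C)C
F7 | step 6 | 2,2'-[(3Z,7E)-10-chloro-3,7-dimethyldeca-3,7-diene-1,1-diyl]bis(4,4,5,5-tetramethyl-1,3,2-dioxaborolane) | CC1(C)OB(OC1(C)C)C(C/C(C)=C\CC/C(C)=C/CCCl)B1OC(C)(C)C(C)(C)O1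
F8 | step 10 | (1R)-3-{[tert-butyl(dimethyl)silyl]oxy}-1-(trimethylstannyl)propyl N,N-di(propan-2-yl)carbamate | C[Sn](C)(C)[C@H](CCO[Si](C)(C)C(C)(C)C)OC(=O)N(C(C)C)C(C)C
F9 | step 12 | methyl (5E,9Z,13R)-13-(2-{[tert-butyl(dimethyl)silyl]oxy}ethyl)-2-(dimethoxyphosphoryl)-6,10,18-trimethyl-14-methylidenenonadeca-5,9,17-trienoate | C=C(CCC=C(C)C)[C@H](CC/C(C)=C\CC/C(C)=C/CCC(C(=O)OC)P(=O)(OC)OC)CCO[Si](C)(C)C(C)(C)C
F10 | step 12 | methyl (5E,9Z,13R)-2-{bis[(trimethylsilyl)oxy]phosphoryl}-13-(2-{[tert-butyl(dimethyl)silyl]oxy}ethyl)-6,10,18-trimethyl-14-methylidenenonadeca-5,9,17-trienoate | C=C(CCC=C(C)C)[C@H](CC/C(C)=C\CC/C(C)=C/CCC(C(=O)OC)P(=O)(O[Si](C)(C)C)O[Si](C)(C)C)CCO[Si](C)(C)C(C)(C)C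
F11 | step 12 | methyl (5E,9Z,13R)-13-(2-{[tert-butyl(dimethyl)silyl]oxy}ethyl)-2-(dichlorophosphoryl)-6,10,18-trimethyl-14-methylidenenonadeca-5,9,17-trienoate | C=C(CCC=C(C)C)[C@H](CC/C(C)=C\CC/C(C)=C/CCC(C(=O)OC)P(=O)(Cl)Cl)CCO[Si](C)(C)C(C)(C)C
A1 | alternative 1 | 2-[(3Z,7E,11Z)-12-bromo-11-({[tert-butyl(dimethyl)silyl]oxy}methyl)-3,7-dimethyldodeca-3,7,11-trien-1-yl]-4,4,5,5-tetramethyl-1,3,2-dioxaborolane | CC1(C)OB(CC/C(C)=C\CC/C(C)=C/CC/C(CO[Si](C)(C)C(C)(C)C)=C/Br)OC1(C)C
A2 | alternative 1 | tert-butyl{[(1Z,4E,8Z,12R)-5,9-dimethyl-12-(4,4,5,5-tetramethyl-1,3,2-dioxaborolan-2-yl)cyclotetradeca-1(14),4,8-trien-1-yl]methoxy}dimethylsilane | CC1(C)OB(OC1(C)C)[C@H]2C/C=C(\CO[Si](C)(C)C(C)(C)C)CC/C=C(\C)CC/C=C(/C)CC2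
A3 | alternative 2 | 18-membered allylic macrolactone: carbonyl on C14, ester oxygen on C16, (E)-C1=C15 bearing the 4-methylpent-3-enyl group on C15, tert-butyldiphenylsilyl ether on the C4 hydroxymethyl, ring alkenes as in the target | O=C1CC/C(C)=C\CC/C(C)=C/CC/C(CO[Si](c2ccccc2)(c2ccccc2)C(C)(C)C)=C/C/C=C(\CCC=C(C)C)CO1
A4 | alternative 2 | 14-membered carbocyclic acid: carboxyl on C14, 6-methylhepta-1,5-dien-2-yl on C1, tert-butyldiphenylsilyl ether, configuration at C1 and C14 as drawn | C=C(CCC=C(C)C)[C@H]1C/C=C(\CO[Si](c2ccccc2)(c2ccccc2)C(C)(C)C)CC/C=C(\C)CC/C=C(/C)C[C@@H]1C(=O)O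
A5 | alternative 3 | open chain with (R)-C1, phenylsulfonyl on C9 of the (E)-C7=C8 allyl unit, bromide on C10 of the (Z)-C11=C12 allyl unit, TBS ether on the C4 hydroxymethyl | C=C(CCC=C(C)C)[C@H](CC/C(C)=C\CBr)C/C=C(\CO[Si](C)(C)C(C)(C)C)CC/C=C(\C)CS(=O)(=O)c1ccccc1
A6 | alternative 3 | 14-membered carbocycle with phenylsulfonyl on C9 (both C9 epimers), TBS ether on the C4 hydroxymethyl | C=C(CCC=C(C)C)[C@H]1C/C=C(\CO[Si](C)(C)C(C)(C)C)CC/C=C(\C)C(S(=O)(=O)c2ccccc2)C/C=C(/C)CC1
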